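**The charge.** A small charge of Q, 10.0% of the D, turned D into Z under held X. I had two earlier runs, and I wanted Z at the end of each new flask.

| setting | north | north-west | zeta | gamma | beta | alpha |
|---|---|---|---|---|---|---|
| D | 0.070 M | 0.11 M | 0.050 M | 0.050 M | 0.050 M | 0.050 M |
| X | 23 mM (held) | 23 mM (held) | 23 mM (held) | 23 mM (held) | 23 mM (held) | 23 mM (held) |
| Q | 5 mM | 5 mM | 5.0 mM | 5.0 mM | 5.0 mM | 5.0 mM |
| temperature | −25 °C | 0 °C | 20 °C | 0 °C | −20 °C |  |
| remark | run made earlier | run made earlier |  |  |  | at −20 °C until 2.5 d, from then on at 20 °C |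
| time |  |  | 5.0 d | 5.0 d | 5.0 d | 5.0 d |

| run | time / d | Z / % | D / % |
|---|---|---|---|
| north | 4.00 | 0 | 96.2 |
| north | 6.00 | 0.1 | 95.5 |
| north | 10.0 | 0 | 95.4 |
| north | 15.0 | 1.3 | 94.3 |
| north | 30.0 | 0.6 | 93.4 |
| north | 50.0 | 2.3 | 90.7 |
| north-west | 1.04 | 3.0 | 95.1 |
| north-west | 1.67 | 2.6 | 94.3 |
| north-west | 3.00 | 4.7 | 89.7 |
| north-west | 5.00 | 5.2 | 84.7 |
| north-west | 8.00 | 7.4 | 78.0 |
| north-west | 15.0 | 9.2 | 64.1 |

(readings scatter by 1 percentage point)

- what was read earlier has a scatter of 1 percentage point, one standard deviation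
- at the start none of X is in solution

* the flask that comes out highest in amount of Z, in percent of the D charged, or "all alike" when all lie within 1.5 percentage points (zeta / gamma / beta / alpha / all alike)
* Z at the end, in percent of the D charged, zeta
* Z at the end, in percent of the D charged, gamma
* Z at the end, in percent of the D charged, beta
* Z at the end, in percent of the D charged, alpha

**Temperature turned.** By hand, cooling should stretch the time constant of the loss of D. I treated the loss of D as a pseudo-first-order decay and used each run's last reading as a fraction of the charge. North lost D at 0.00195 /d at −25 °C, and north-west at 0.0296 /d at 0 °C. That gap was 1.18 decades. I stretched it in proportion to degrees, so −20 °C to 20 °C spanned 1.89 decades, a rate factor of 77.7. From 0 °C to 20 °C the factor was 8.81.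

**Switch turned.** Alpha counted 2.53 d of warm days, meaning days at 20 °C giving equal progress, with each colder day divided by its rate factor. Its cold half added 0.0322 d, far less than its warm half of 2.50 d. So I expected alpha's end to resemble zeta at 2.5 d.

**Time turned.** By hand, more warm days should mean more Z. But in north-west, Z read 45.6% of the D lost at 3.00 d and 25.6% at 15.0 d. So a longer run might not give more Z.

**The forecast.** It chose alpha, with 10.5% there, 9.5% for zeta, 6% for gamma and 0.7% for beta. It expected that “Z would then peak near 10% at about 2.5 d”. My clock gave a position, not a height.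

**The flask.** Alpha came out highest at 22.5%, against the forecast's 10.5%; zeta gave 6.87%, gamma 10.6% and beta 0.286%.

    D + Q ⇌ J (K = 33.2 /M, k = 0.147 /M/min, Ea = 60.0 kJ/mol, ΔH = −14.0 kJ/mol)
    E + J ⇌ G (K = 27.7 /M, k = 1.57 /M/min, Ea = 66.0 kJ/mol, ΔH = 15.0 kJ/mol)
    G → Q + Z (k = 0.0355 /min, Ea = 96.0 kJ/mol)
    X ⇌ E, rate k4*(csat - [E]) (kL = 0.00269 /min)
    E + Z → L (k = 0.0406 /M/min, Ea = 54.0 kJ/mol)
    (constants at 20 °C)

Until 2.5 d, D and Q filled J and G in alpha, which then held 31.7% J, 6.68% G and 0.0802% Z. After the warming, G gave Q and Z while E turned Z into L, and alpha ended with 24.6% D and 22.5% Z. At 2.53 d of warm days, alpha compared with zeta at 2.50 d, which held 27.6% D and 23.8% Z. Gamma, left until 50.0 d, counted 5.68 d warm days and held 1.57% Z and 95.4% L, where zeta at 5.00 d held 6.87% Z and 88.0% L.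

The data come from a simulation for substances that don't exist, noise included.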